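## Structural features

The target is a flavanone: benzene ring A is fused through C4a and C8a to a dihydropyranone ring C (O1, C2, C3, C4=O), and a 3,4-dihydroxyphenyl ring B sits on C2. Ring A carries the complete phloroglucinol oxygen pattern, differentiated three ways (a free hydroxyl on C5 that is hydrogen-bonded to the C4 carbonyl, a methyl ether on C7 and the ring oxygen O1 on C8a), with a 3-methylbut-2-enyl (prenyl) group on C8 and hydrogen only on C6. There is one stereocentre, C2 (S), benzylic, bound to O1 and β to the ketone; it has no neighbouring stereocentre. Fragile elements are the β-aryloxy ketone (base or strong acid opens ring C to the 2'-hydroxychalcone and erases C2), the trisubstituted prenyl alkene (strong acid, boranes, hydrogenation) and the oxidisable catechol. The real difficulty is twofold: placing methyl, hydrogen and prenyl correctly around ring A, and delivering C2 as one enantiomer although it stands in a reversible oxa-Michael relationship to the carbonyl. The key step uses the fact that O1 is the only link between C2 and the aromatic carbon C8a, and that C8a is ortho to C4a, which carries the C4–C3–C2 chain. Ring C can therefore be closed at O1–C8a with C2 arriving as a finished carbinol, and the oxygen originally on C8a becomes expendable: it first steers the prenyl group to C8 and then leaves as triflate.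

## Logic of the disconnections

**19 ⇒ 18.** The three phenolic O–H groups (O5, O3', O4') are traced back to methoxymethyl acetals. Acetal hydrolysis is the one deprotection that neither reduces the prenyl alkene nor brings base near the β-aryloxy ketone. The gain is that every earlier step works on a fully masked polyphenol. The forward step must use acid mild enough to spare the alkene and C2; this is realistic because no free phenol flanks the prenyl group (C7 is a methyl ether, C8a carries the ring oxygen), so acid cyclisation onto the alkene has no nucleophile.

**18 ⇒ 17 ⇒ 16.** No skeletal bond is cut; the C4=O π-bond is taken back to a C4–OH (17) and this to a C4–O–Si ether (16). With C4 at the alcohol level ring C holds no carbonyl while base and palladium are present, so chalcone formation, retro-aldol cleavage and epimerisation at C2 are excluded there. The price is a temporary, uncontrolled stereocentre at C4. The forward steps must be a neutral desilylation and a non-basic, buffered oxidation of an acid-labile, electron-rich benzylic alcohol.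

**16 ⇒ 15.** The O1–C8a bond is cut, opening ring C to an aryl triflate and a free (S)-carbinol. Of the two bonds that O1 makes in ring C, this is the one whose formation leaves every bond at C2 (to O1, C3, the ring B carbon and hydrogen) untouched, and it turns the C8a oxygen into a leaving group. The gain is one ring and an acyclic precursor whose stereocentre comes from a ketone. The forward step must make C–O reductive elimination at a doubly ortho-substituted arylpalladium centre faster than β-hydride elimination of a benzylic alkoxide, and must keep the triflate intact until palladium inserts.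

**15 ⇒ 14.** The C2–H bond is cut, returning the stereocentre to a prochiral aryl ketone. Aryl alkyl ketones are the best-behaved substrates for catalytic enantioselective reduction. The forward step must be catalyst-controlled in the presence of the racemic C4 centre and must use a hydride source that does not hydroborate the prenyl alkene.

**14 ⇒ 9 + 11 (through 12 and 13).** The C3–C4 bond and the C4 O–Si bond are cut: an aldol addition of the methyl ketone enolate 12 to the non-enolisable aldehyde 9, with the aldolate 13 silylated in the same flask. This divides the molecule into a ring A piece and a ring B piece of similar size. The forward step must trap 13 cold, before retro-aldol reversal or transfer of the triflyl group from the phenolic oxygen to the neighbouring alkoxide can occur.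

**11 ⇒ 10.** Two catechol O–CH2 bonds are cut. The acetals are base-stable through enolate chemistry and fall off in the final acid step with the C5 acetal, so no separate deprotection is added.

**9 ⇒ 8.** The O–S bond of the triflate is cut. The phenol on the future C8a is the hydroxyl left free by the preceding rearrangement, so no selectivity question arises. The forward step must sulfonylate a hindered, chelated phenol.

**8 ⇒ 6 (through 7).** The bond between the ring carbon (future C8) and the allylic CH2 is cut with allyl transposition, a retro-Claisen operation that places the C5 unit on the neighbouring oxygen as a 1,1-dimethylallyl ether. The position of the prenyl group is then dictated by which oxygen carries the allyl group, not by the intrinsic reactivity of ring A. The forward step needs a free ortho position next to that oxygen; the other ortho position carries the formyl group.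

**6 ⇒ 3 + 5, and 5 ⇒ 4.** The aryl O–C(tertiary allyl) bond is cut to phenol 3 and carbonate 5; the carbonate C–O bond is cut back to alcohol 4. The forward step must bond the phenoxide to the more substituted allyl terminus.

**3 ⇒ 2 ⇒ 1.** One O–CH2 (acetal) and one O–CH3 bond are cut. In 2 the two ortho hydroxyls are equivalent, so single protection creates no regiochemical problem. In 1 the 4-hydroxyl is the most acidic and the only one not tied to the formyl group. The forward steps depend on stopping after one alkylation each.

## Other disconnections considered

Alternative 1: The cut passes through C4a–C8a, C5–C6 and C7–C8, so rings A and C arise together from three alkynes. In the forward direction the tethered diyne A1 (an ethoxy-substituted ynone joined through C3 and C2 to an alkynyl ether that already carries the prenyl chain) would combine with methoxyacetylene A2 under [Rh(cod)2]BF4 and BINAP to give the 5-O-ethyl flavanone A3.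
- In favour: three C–C bonds and two rings form in one atom-economical operation; the substitution of ring A is written into the alkyne termini; C4 is a ketone from the start; C2 is a spectator.
- Where it is equal or better: in bond-forming power per step it is clearly better than the chosen plan, and after its key step it is at least equal (de-ethylation at O5 and acetal removal against three steps).
- Against: A1 contains a secondary benzylic alkynyl ether at C2, a class prone to retro-ene fragmentation and sigmatropic rearrangement on mild warming, and a β-alkynyloxy ketone that can eliminate. The stereocentre is therefore at risk before the key step.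
- Against: the skipped enyne of the prenyl arm offers the rhodacycle an extra π-ligand and allylic hydrogens. The orientation of A2 (methoxy to C7, not C6) rests on electronic bias alone, with no tether. A2 is volatile and self-oligomerises.
- Against: removing the ethyl group of A3 beside the C7 methyl ether needs a chelating Lewis acid, which the prenyl group tolerates poorly.
- Comparison: the chosen plan keeps an intact aromatic ring and asks its key step for one bond with a single possible regiochemistry, using storable intermediates. The total step count is expected to be similar once the preparation of A1 is included.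

Alternative 2: The cut is at C3–C4 together with C2–H. In the forward direction the salicylaldehyde A4, whose C8a oxygen carries a 1-arylvinyl group, would undergo intramolecular hydroacylation under [Rh(cod)2]BF4 and a chiral bisphosphine: the aldehyde C–H adds across the enol ether double bond to give A5.
- In favour: the C5 hydroxyl needs no protection and serves as the chelating anchor that holds the acylrhodium hydride and suppresses decarbonylation; C4 is at the ketone level throughout; ring A of A4 can be made by the same Claisen logic as 8.
- Where it is equal or better: A5 is one acetal hydrolysis from 19, which is better than the three steps after the chosen key step; and the stereocentre is created catalytically in the ring-forming step itself, which is more direct than a separate reduction.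
- Against: A4 is an α-aryl vinyl aryl ether on a hindered, doubly flanked oxygen. It is hard to make (methylenation of an aryl ester would require masking the aldehyde) and is very acid-labile.
- Against: hydride must go to C2 and acyl to C3 (six-membered closure). Closure at the internal alkene carbon to a five-membered ring with a quaternary centre is a plausible competitor.
- Against: face selection on a 1,1-disubstituted enol ether has no second binding point, and a 5-hydroxyflavanone formed in the presence of a basic rhodium phenoxide can reopen to the chalcone, eroding C2.
- Comparison: the chosen plan sets C2 by a ketone reduction with a dependable stereochemical model and keeps C2 away from any carbonyl until the end. It pays for this with protecting-group and redox steps.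

Alternative 3: The cut is at C2–C3. In the forward direction the aryl diazomethyl ketone A6, whose C8a oxygen carries the ring B benzyl group, would be decomposed by Rh2(PTTL)4 (enantiomer giving the (2S)-flavanone); the carbene at C3 would insert into a benzylic C–H bond next to O1 to give A7.
- In favour: A6 is assembled from achiral pieces by O-benzylation and diazoketone formation; the C–H bond is doubly activated (benzylic and α to oxygen); the product is at the correct oxidation level.
- Where it is equal or better: the step count after the key step (two deprotections) and probably overall is equal or better, and the stereocentre and ring form in one C–C bond-forming event.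
- Against: an acceptor-only carbene is highly reactive and poorly discriminating. Closure to a six-membered ring is intrinsically slower than the usual five-membered insertion.
- Against: the ether oxygen O1 is placed for five-membered oxonium ylide formation followed by a benzyl shift, which is expected to be a major competitor. Addition to the electron-rich ring B and to the prenyl alkene are further diversions.
- Against: enantiocontrol by a carboxylate-bridged dirhodium catalyst is least secure for exactly this carbene class. Making A6 from a hindered acid derivative also requires diazomethane-type reagents, a safety disadvantage.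
- Comparison: in the chosen plan no comparable chemoselectivity question is built into the substrate, since the palladium alkoxide has only one aryl partner.

Key step: step 10

Assumption: the C4 silyloxy carbon is formed without control. 14 is racemic, and 15, 16 and 17 are carried as mixtures of C4 epimers, each (S) at the C2-destined carbon; they converge when C4 becomes the carbonyl carbon of 18.

## Route

Step 1
Reactants: 1 2,4,6-trihydroxybenzaldehyde
Product: 2 2,6-dihydroxy-4-methoxybenzaldehyde
Conditions: Me2SO4 (1.0 equiv), K2CO3 (1.0 equiv), acetone, 0 °C → rt
Reagents that add atoms: dimethyl sulfate, COS(=O)(=O)OC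
Why: Williamson-type O-methylation; the 4-hydroxyl is para to the formyl group, the most acidic and the only one not engaged in a hydrogen bond to C=O, so one equivalent of base and electrophile should alkylate it first, and a hard sulfate ester in an aprotic solvent favours attack through oxygen over ring carbon.

Step 2
Reactants: 2 2,6-dihydroxy-4-methoxybenzaldehyde
Product: 3 2-hydroxy-4-methoxy-6-(methoxymethoxy)benzaldehyde
Conditions: MOMCl (1.1 equiv), i-Pr2NEt, CH2Cl2, 0 °C
Reagents that add atoms: chloromethyl methyl ether, COCCl
Why: Acetal-type O-alkylation (MOM protection); the two ortho hydroxyls are equivalent, and once one is capped the other is locked in a hydrogen bond to the formyl oxygen, so an amine base should stop at the mono-ether.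

Step 3
Reactants: 4 2-methylbut-3-en-2-ol
Product: 5 tert-butyl 2-methylbut-3-en-2-yl carbonate
Conditions: n-BuLi, THF, 0 °C; then Boc2O, 0 °C → rt
Reagents that add atoms: di-tert-butyl dicarbonate, CC(C)(C)OC(=O)OC(=O)OC(C)(C)C
Why: Acylation of a tertiary lithium alkoxide by the dicarbonate (carbonate formation); deprotonation first is needed because the tertiary alcohol is a poor nucleophile.

Step 4
Reactants: 3 2-hydroxy-4-methoxy-6-(methoxymethoxy)benzaldehyde; 5 tert-butyl 2-methylbut-3-en-2-yl carbonate
Product: 6 4-methoxy-2-(methoxymethoxy)-6-(2-methylbut-3-en-2-yloxy)benzaldehyde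
Conditions: Pd(PPh3)4 (3 mol %), THF, 0 °C
Reagents that add atoms: none
Why: Tsuji–Trost decarboxylative O-allylation; ionisation of 5 gives a 1,1-dimethylallylpalladium cation and tert-butoxide, which deprotonates the chelated phenol, and the phenoxide should attack the more substituted allyl terminus under kinetic control at low temperature to give the tertiary ether.

Step 5
Reactants: 6 4-methoxy-2-(methoxymethoxy)-6-(2-methylbut-3-en-2-yloxy)benzaldehyde
Product: 8 2-hydroxy-4-methoxy-6-(methoxymethoxy)-3-(3-methylbut-2-enyl)benzaldehyde, via ortho-dienone 7 (not isolated)
Conditions: PhMe, 120 °C (sealed vessel)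
Reagents that add atoms: none
Why: Aromatic Claisen rearrangement; the [3,3] shift goes to the only hydrogen-bearing ortho carbon (the future C8), allyl inversion converts the 1,1-dimethylallyl ether into the 3-methylbut-2-enyl group, and tautomerisation of 7 restores the phenol on the future C8a.

Step 6
Reactants: 8 2-hydroxy-4-methoxy-6-(methoxymethoxy)-3-(3-methylbut-2-enyl)benzaldehyde
Product: 9 2-formyl-5-methoxy-3-(methoxymethoxy)-6-(3-methylbut-2-enyl)phenyl trifluoromethanesulfonate
Conditions: Tf2O, pyridine, CH2Cl2, −10 → 0 °C
Reagents that add atoms: trifluoromethanesulfonic anhydride, O=S(=O)(OS(=O)(=O)C(F)(F)F)C(F)(F)F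
Why: O-Sulfonylation of a phenol (triflation); the anhydride is reactive enough for a chelated, flanked phenol, and excess pyridine keeps the medium free of acid so the acetal and the alkene survive.

Step 7
Reactants: 10 3',4'-dihydroxyacetophenone
Product: 11 3',4'-bis(methoxymethoxy)acetophenone
Conditions: MOMCl (2.5 equiv), i-Pr2NEt, CH2Cl2, 0 °C → rt
Reagents that add atoms: chloromethyl methyl ether, COCCl
Why: Double MOM protection of a catechol; neither hydroxyl is chelated to the para/meta acetyl group, so both should alkylate under amine base.

Step 8
Reactants: 11 3',4'-bis(methoxymethoxy)acetophenone; 9 2-formyl-5-methoxy-3-(methoxymethoxy)-6-(3-methylbut-2-enyl)phenyl trifluoromethanesulfonate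
Product: 14 rac-2-{1-(tert-butyldimethylsilyloxy)-3-oxo-3-[3,4-bis(methoxymethoxy)phenyl]propyl}-5-methoxy-3-(methoxymethoxy)-6-(3-methylbut-2-enyl)phenyl trifluoromethanesulfonate, via lithium enolate 12 (not isolated), via lithium aldolate 13 (not isolated)
Conditions: LiN(SiMe3)2, THF, −78 °C; 9, −78 °C; then TBSOTf, −78 → −40 °C; NaHCO3 (aq)
Reagents that add atoms: tert-butyldimethylsilyl trifluoromethanesulfonate, CC(C)(C)[Si](C)(C)OS(=O)(=O)C(F)(F)F; lithium bis(trimethylsilyl)amide, [Li+].C[Si](C)(C)[N-][Si](C)(C)C (lithium in 12 and 13 only)
Why: Directed lithium-enolate aldol addition to a non-enolisable aldehyde followed by O-silylation of the aldolate in the same flask; trapping 13 at low temperature should forestall retro-aldol reversal, dehydration and triflyl transfer to the adjacent alkoxide. The new C4 centre is racemic by design.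

Step 9
Reactants: 14 rac-2-{1-(tert-butyldimethylsilyloxy)-3-oxo-3-[3,4-bis(methoxymethoxy)phenyl]propyl}-5-methoxy-3-(methoxymethoxy)-6-(3-methylbut-2-enyl)phenyl trifluoromethanesulfonate
Product: 15 2-{(3S)-1-(tert-butyldimethylsilyloxy)-3-hydroxy-3-[3,4-bis(methoxymethoxy)phenyl]propyl}-5-methoxy-3-(methoxymethoxy)-6-(3-methylbut-2-enyl)phenyl trifluoromethanesulfonate (both epimers at the silyloxy carbon)
Conditions: (R)-2-methyl-CBS-oxazaborolidine (20 mol %), catecholborane, PhMe, −78 → −40 °C; MeOH, then NaHCO3 (aq)
Reagents that add atoms: none
Why: Corey–Bakshi–Shibata reduction; the (R)-oxazaborolidine binds the carbonyl oxygen anti to the aryl group (large) and delivers hydride to the face that gives the (S)-carbinol, as with simple aryl alkyl ketones. Catecholborane at low temperature is chosen over BH3 so that the prenyl alkene is not hydroborated.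

Step 10
Reactants: 15 2-{(3S)-1-(tert-butyldimethylsilyloxy)-3-hydroxy-3-[3,4-bis(methoxymethoxy)phenyl]propyl}-5-methoxy-3-(methoxymethoxy)-6-(3-methylbut-2-enyl)phenyl trifluoromethanesulfonate (both epimers at the silyloxy carbon)
Product: 16 (2S)-4-(tert-butyldimethylsilyloxy)-7-methoxy-5-(methoxymethoxy)-2-[3,4-bis(methoxymethoxy)phenyl]-8-(3-methylbut-2-enyl)chroman (both C4 epimers)
Conditions: Pd(OAc)2 (5 mol %), 2-di-tert-butylphosphino-2',4',6'-triisopropylbiphenyl (10 mol %), K3PO4 (anhydrous, 2 equiv), PhMe, 80 °C
Reagents that add atoms: none
Why: Pd(OAc)2 is reduced in the flask to a monoligated zerovalent palladium species, which adds oxidatively to the C8a–O(triflate) bond; phosphate then deprotonates the palladium-bound C2 hydroxyl to give a seven-membered aryl(alkoxo) complex of divalent palladium, and C–O reductive elimination forms O1–C8a. The closest known reaction type is the Buchwald-type intramolecular etherification of aryl halides and sulfonates with secondary alcohols, which is established for chromans. Ring C closes in a 6-exo sense: the C2 oxygen attacks C8a while the departing triflate lies outside the new ring. No stereocentre is created; only the O–H bond of the carbinol is exchanged for O–Pd and then O–C, so the (S) configuration from step 9 is carried over, and C4 remains a mixture. The step needs reductive elimination to be faster than β-hydride elimination of the benzylic palladium alkoxide, which would return a ketone and a reduced arene; the large di-tert-butylbiaryl ligand and the favourable six-membered closure are relied on for this. It also needs the triflate S–O bond to survive until insertion, which an insoluble weak base in toluene favours. The C4 silyl ether removes the only other hydroxyl that could bind palladium and leaves no carbonyl in the molecule, so retro-aldol cleavage, chalcone formation and epimerisation have no pathway.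

Step 11
Reactants: 16 (2S)-4-(tert-butyldimethylsilyloxy)-7-methoxy-5-(methoxymethoxy)-2-[3,4-bis(methoxymethoxy)phenyl]-8-(3-methylbut-2-enyl)chroman (both C4 epimers)
Product: 17 (2S)-7-methoxy-5-(methoxymethoxy)-2-[3,4-bis(methoxymethoxy)phenyl]-8-(3-methylbut-2-enyl)chroman-4-ol (both C4 epimers)
Conditions: Bu4NF, THF, rt
Reagents that add atoms: none
Why: Fluoride-induced cleavage of a silyl ether; the conditions are non-acidic, so the electron-rich benzylic C4–O bond should not ionise, and there is no carbonyl for the basic fluoride to act on.

Step 12
Reactants: 17 (2S)-7-methoxy-5-(methoxymethoxy)-2-[3,4-bis(methoxymethoxy)phenyl]-8-(3-methylbut-2-enyl)chroman-4-ol (both C4 epimers)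
Product: 18 (2S)-7-methoxy-5-(methoxymethoxy)-2-[3,4-bis(methoxymethoxy)phenyl]-8-(3-methylbut-2-enyl)chroman-4-one
Conditions: Dess–Martin periodinane, pyridine, CH2Cl2, 0 °C → rt
Reagents that add atoms: none
Why: Dess–Martin oxidation of a secondary benzylic alcohol; it is fast and near neutral when buffered with pyridine, leaves the trisubstituted alkene and acetals alone, and both C4 epimers converge on one ketone without exposing the new β-aryloxy ketone to strong base.

Step 13
Reactants: 18 (2S)-7-methoxy-5-(methoxymethoxy)-2-[3,4-bis(methoxymethoxy)phenyl]-8-(3-methylbut-2-enyl)chroman-4-one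
Product: 19 (2S)-2-(3,4-dihydroxyphenyl)-5-hydroxy-7-methoxy-8-(3-methylbut-2-enyl)chroman-4-one
Conditions: HCl (3 M aq)/MeOH, 40 °C
Reagents that add atoms: none
Why: Acid-catalysed acetal cleavage with transfer of the methoxymethyl groups to methanol; the prenyl group has no neighbouring free phenol to cyclise onto, and dilute acid at mild temperature should not open ring C, so C2 is retained.

## Compound list

1 | 2,4,6-trihydroxybenzaldehyde | O=Cc1c(O)cc(O)cc1O | starting material
2 | 2,6-dihydroxy-4-methoxybenzaldehyde | COc1cc(O)c(C=O)c(O)c1 | intermediate
3 | 2-hydroxy-4-methoxy-6-(methoxymethoxy)benzaldehyde | COc1cc(OCOC)c(C=O)c(O)c1 | intermediate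
4 | 2-methylbut-3-en-2-ol | C=CC(C)(C)O | starting material
5 | tert-butyl 2-methylbut-3-en-2-yl carbonate | C=CC(C)(C)OC(=O)OC(C)(C)C | intermediate
6 | 4-methoxy-2-(methoxymethoxy)-6-(2-methylbut-3-en-2-yloxy)benzaldehyde | COc1cc(OCOC)c(C=O)c(OC(C)(C)C=C)c1 | intermediate
7 | ortho-dienone, rac-2-formyl-5-methoxy-3-(methoxymethoxy)-6-(3-methylbut-2-enyl)cyclohexa-2,4-dien-1-one | O=C1C(C=O)=C(OCOC)C=C(OC)C1CC=C(C)C | intermediate (not isolated)
8 | 2-hydroxy-4-methoxy-6-(methoxymethoxy)-3-(3-methylbut-2-enyl)benzaldehyde | COc1cc(OCOC)c(C=O)c(O)c1CC=C(C)C | intermediate
9 | 2-formyl-5-methoxy-3-(methoxymethoxy)-6-(3-methylbut-2-enyl)phenyl trifluoromethanesulfonate | COc1cc(OCOC)c(C=O)c(OS(=O)(=O)C(F)(F)F)c1CC=C(C)C | intermediate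
10 | 3',4'-dihydroxyacetophenone | CC(=O)c1ccc(O)c(O)c1 | starting material
11 | 3',4'-bis(methoxymethoxy)acetophenone | CC(=O)c1ccc(OCOC)c(OCOC)c1 | intermediate
12 | lithium enolate, lithium 1-[3,4-bis(methoxymethoxy)phenyl]ethenolate | [Li+].[O-]C(=C)c1ccc(OCOC)c(OCOC)c1 | intermediate (not isolated)
13 | lithium aldolate, lithium salt of rac-2-{1-hydroxy-3-oxo-3-[3,4-bis(methoxymethoxy)phenyl]propyl}-5-methoxy-3-(methoxymethoxy)-6-(3-methylbut-2-enyl)phenyl trifluoromethanesulfonate | COc1cc(OCOC)c(C([O-])CC(=O)c2ccc(OCOC)c(OCOC)c2)c(OS(=O)(=O)C(F)(F)F)c1CC=C(C)C.[Li+] | intermediate (not isolated)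
14 | rac-2-{1-(tert-butyldimethylsilyloxy)-3-oxo-3-[3,4-bis(methoxymethoxy)phenyl]propyl}-5-methoxy-3-(methoxymethoxy)-6-(3-methylbut-2-enyl)phenyl trifluoromethanesulfonate | COc1cc(OCOC)c(C(O[Si](C)(C)C(C)(C)C)CC(=O)c2ccc(OCOC)c(OCOC)c2)c(OS(=O)(=O)C(F)(F)F)c1CC=C(C)C | intermediate
15 | 2-{(3S)-1-(tert-butyldimethylsilyloxy)-3-hydroxy-3-[3,4-bis(methoxymethoxy)phenyl]propyl}-5-methoxy-3-(methoxymethoxy)-6-(3-methylbut-2-enyl)phenyl trifluoromethanesulfonate, both epimers at the silyloxy carbon | COc1cc(OCOC)c(C(O[Si](C)(C)C(C)(C)C)C[C@H](O)c2ccc(OCOC)c(OCOC)c2)c(OS(=O)(=O)C(F)(F)F)c1CC=C(C)C | intermediate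
16 | (2S)-4-(tert-butyldimethylsilyloxy)-7-methoxy-5-(methoxymethoxy)-2-[3,4-bis(methoxymethoxy)phenyl]-8-(3-methylbut-2-enyl)chroman, both C4 epimers | COc1cc(OCOC)c2c(c1CC=C(C)C)O[C@H](c1ccc(OCOC)c(OCOC)c1)CC2O[Si](C)(C)C(C)(C)C | intermediate
17 | (2S)-7-methoxy-5-(methoxymethoxy)-2-[3,4-bis(methoxymethoxy)phenyl]-8-(3-methylbut-2-enyl)chroman-4-ol, both C4 epimers | COc1cc(OCOC)c2c(c1CC=C(C)C)O[C@H](c1ccc(OCOC)c(OCOC)c1)CC2O | intermediate
18 | (2S)-7-methoxy-5-(methoxymethoxy)-2-[3,4-bis(methoxymethoxy)phenyl]-8-(3-methylbut-2-enyl)chroman-4-one | COc1cc(OCOC)c2c(c1CC=C(C)C)O[C@H](c1ccc(OCOC)c(OCOC)c1)CC2=O | intermediate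
19 | (2S)-2-(3,4-dihydroxyphenyl)-5-hydroxy-7-methoxy-8-(3-methylbut-2-enyl)chroman-4-one | COc1cc(O)c2c(c1CC=C(C)C)O[C@H](c1ccc(O)c(O)c1)CC2=O | target

## Step count and least certain steps

Total step count: 13. Longest linear sequence: 11 steps (steps 1, 2, 4, 5, 6, 8, 9, 10, 11, 12 and 13, from 1 to 19).

**Step 10 (key step).** The most likely failure is β-hydride elimination of the palladium alkoxide overtaking C–O reductive elimination at the doubly ortho-substituted aryl centre, which reduces the triflate position and re-oxidises the carbinol. Cleavage of the triflate S–O bond by base before insertion, and migration of the silyl group from the C4 oxygen to the C2 oxygen, are secondary risks. The fallback reverses the polarity of the closure and forms O1–C2 instead, setting out from 14 and rejoining at 16. 14 would be reduced with (S)-2-methyl-CBS-oxazaborolidine and catecholborane to 2-{(3R)-1-(tert-butyldimethylsilyloxy)-3-hydroxy-3-[3,4-bis(methoxymethoxy)phenyl]propyl}-5-methoxy-3-(methoxymethoxy)-6-(3-methylbut-2-enyl)phenyl trifluoromethanesulfonate F1 as a mixture of epimers at the silyloxy carbon. The triflate of F1 would be cleaved with Et4NOH in dioxane to 2-{(3R)-1-(tert-butyldimethylsilyloxy)-3-hydroxy-3-[3,4-bis(methoxymethoxy)phenyl]propyl}-5-methoxy-3-(methoxymethoxy)-6-(3-methylbut-2-enyl)phenol F2 without touching the silyl ether. Mitsunobu cyclisation of F2 with PPh3 and diisopropyl azodicarboxylate in THF at 0 °C would then let the phenol displace the activated carbinol with inversion, giving (2S)-configured 16.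

**Step 8.** The aldol addition may reverse before the aldolate is silylated, the triflyl group may shift from the phenolic oxygen to the adjacent alkoxide, or the enolate may attack sulfur. The fallback avoids any free alkoxide; it sets out from 11 and 9 and rejoins at 14. 11 would be converted with Me3SiOTf and Et3N into trimethyl{1-[3,4-bis(methoxymethoxy)phenyl]ethenyloxy}silane F3 in CH2Cl2 at 0 °C. A Mukaiyama aldol addition of F3 to 9 catalysed by Sc(OTf)3 in CH2Cl2 at −78 °C, with aqueous work-up, would give rac-2-{1-hydroxy-3-oxo-3-[3,4-bis(methoxymethoxy)phenyl]propyl}-5-methoxy-3-(methoxymethoxy)-6-(3-methylbut-2-enyl)phenyl trifluoromethanesulfonate F4 as the free aldol. F4 would be silylated with TBSOTf and 2,6-lutidine to 14.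

**Step 9.** Facial selectivity may be poor for the enantiomer of racemic 14 that is mismatched with the catalyst, lowering the enantiomeric purity at C2 of the pooled material; hydroboration of the prenyl alkene is the second risk. The fallback is Noyori–Ikariya transfer hydrogenation of 14 with RuCl[(S,S)-TsDPEN](p-cymene) in HCO2H/Et3N at rt. It should give the same (S)-carbinol 15 by a metal–ligand bifunctional hydride transfer that does not touch alkenes, so it sets out from 14 and rejoins at 15 without new intermediates.

**Step 4.** The chelated, weakly nucleophilic phenoxide may react slowly, attack the unsubstituted allyl terminus, or the tertiary ether may isomerise to the linear one; step 5 would then deliver the wrong C-substituent. The fallback sets out from 3 and rejoins at 6. 3 would be alkylated with 3-chloro-3-methylbut-1-yne (CuCl2·2H2O cat., DBU, MeCN, 0 °C) to 4-methoxy-2-(methoxymethoxy)-6-(2-methylbut-3-yn-2-yloxy)benzaldehyde F5 , in which the tertiary attachment is fixed by the reagent. Semi-hydrogenation of F5 with H2 over Pd/CaCO3 poisoned with Pb(OAc)2 and quinoline in EtOAc would then give 6.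

**Step 1.** Alkylation may continue past the first methyl group or fail to discriminate cleanly among the three hydroxyls. The fallback replaces selective alkylation by selective dealkylation; it sets out from 1 and rejoins at 2. 1 would be fully methylated (excess Me2SO4, K2CO3, acetone, reflux) to 2,4,6-trimethoxybenzaldehyde F6 in one operation. Chelation-directed cleavage of the two methyl ethers of F6 that stand ortho to the formyl group, with AlCl3 in CH2Cl2 at reflux, would then give 2; the site is decided by coordination to the carbonyl, not by acidity.

## Further compounds

F1 | step 10 | 2-{(3R)-1-(tert-butyldimethylsilyloxy)-3-hydroxy-3-[3,4-bis(methoxymethoxy)phenyl]propyl}-5-methoxy-3-(methoxymethoxy)-6-(3-methylbut-2-enyl)phenyl trifluoromethanesulfonate, both epimers at the silyloxy carbon | COc1cc(OCOC)c(C(O[Si](C)(C)C(C)(C)C)C[C@@H](O)c2ccc(OCOC)c(OCOC)c2)c(OS(=O)(=O)C(F)(F)F)c1CC=C(C)C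
F2 | step 10 | 2-{(3R)-1-(tert-butyldimethylsilyloxy)-3-hydroxy-3-[3,4-bis(methoxymethoxy)phenyl]propyl}-5-methoxy-3-(methoxymethoxy)-6-(3-methylbut-2-enyl)phenol, both epimers at the silyloxy carbon | COc1cc(OCOC)c(C(O[Si](C)(C)C(C)(C)C)C[C@@H](O)c2ccc(OCOC)c(OCOC)c2)c(O)c1CC=C(C)C
F3 | step 8 | trimethyl{1-[3,4-bis(methoxymethoxy)phenyl]ethenyloxy}silane | C=C(O[Si](C)(C)C)c1ccc(OCOC)c(OCOC)c1
F4 | step 8 | rac-2-{1-hydroxy-3-oxo-3-[3,4-bis(methoxymethoxy)phenyl]propyl}-5-methoxy-3-(methoxymethoxy)-6-(3-methylbut-2-enyl)phenyl trifluoromethanesulfonate | COc1cc(OCOC)c(C(O)CC(=O)c2ccc(OCOC)c(OCOC)c2)c(OS(=O)(=O)C(F)(F)F)c1CC=C(C)C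
F0 | step 9 | none | none
F5 | step 4 | 4-methoxy-2-(methoxymethoxy)-6-(2-methylbut-3-yn-2-yloxy)benzaldehyde | COc1cc(OCOC)c(C=O)c(OC(C)(C)C#C)c1
F6 | step 1 | 2,4,6-trimethoxybenzaldehyde | COc1cc(OC)c(C=O)c(OC)c1
A1 | alternative 1 | (5S)-1-ethoxy-5-[3,4-bis(methoxymethoxy)phenyl]-5-(5-methylhex-4-en-1-ynyloxy)pent-1-yn-3-one | CCOC#CC(=O)C[C@H](OC#CCC=C(C)C)c1ccc(OCOC)c(OCOC)c1
A2 | alternative 1 | methoxyacetylene | COC#C
A3 | alternative 1 | (2S)-5-ethoxy-7-methoxy-2-[3,4-bis(methoxymethoxy)phenyl]-8-(3-methylbut-2-enyl)chroman-4-one | COc1cc(OCC)c2c(c1CC=C(C)C)O[C@H](c1ccc(OCOC)c(OCOC)c1)CC2=O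
A4 | alternative 2 | 2-{1-[3,4-bis(methoxymethoxy)phenyl]ethenyloxy}-6-hydroxy-4-methoxy-3-(3-methylbut-2-enyl)benzaldehyde | COc1cc(O)c(C=O)c(OC(=C)c2ccc(OCOC)c(OCOC)c2)c1CC=C(C)C
A5 | alternative 2 | (2S)-5-hydroxy-7-methoxy-2-[3,4-bis(methoxymethoxy)phenyl]-8-(3-methylbut-2-enyl)chroman-4-one | COc1cc(O)c2c(c1CC=C(C)C)O[C@H](c1ccc(OCOC)c(OCOC)c1)CC2=O
A6 | alternative 3 | 2-diazo-1-[2-{[3,4-bis(methoxymethoxy)phenyl]methoxy}-6-(tert-butyldimethylsilyloxy)-4-methoxy-3-(3-methylbut-2-enyl)phenyl]ethanone | COc1cc(O[Si](C)(C)C(C)(C)C)c(C(=O)C=[N+]=[N-])c(OCc2ccc(OCOC)c(OCOC)c2)c1CC=C(C)C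
A7 | alternative 3 | (2S)-5-(tert-butyldimethylsilyloxy)-7-methoxy-2-[3,4-bis(methoxymethoxy)phenyl]-8-(3-methylbut-2-enyl)chroman-4-one | COc1cc(O[Si](C)(C)C(C)(C)C)c2c(c1CC=C(C)C)O[C@H](c1ccc(OCOC)c(OCOC)c1)CC2=O
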